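At early times none of the solid substrate is in solution, so whatever single product or bis adduct a reading shows has first dissolved.

| setting | east | noon | dawn |
|---|---|---|---|
| solid substrate | 0.67 mM | 1.0 mM | 1.0 mM |
| partner | 3 mM | 3.00 mM | 0.800 mM |
| remark | run made earlier |  |  |
| time |  | 3.0 min | 3.0 min |

- east (time / s: bis adduct / %, single product / %): 12.0: 3, 4; 25.0: 16, 5; 40.0: 28, 7; 50.0: 37, 9; 60.0: 45, 6

(each reading ± 2 percentage points)

- solid substrate is a solid; its amount is given per volume of the solution
- at the start none of the solid substrate is in solution

- which of these holds the largest part of the solid substrate at the end of noon (other mono adduct / solid substrate / bis adduct / single product)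
- which of these holds the largest part of the solid substrate at the end of dawn (other mono adduct / solid substrate / bis adduct / single product)
- bis adduct at the end of noon, in percent of the solid substrate charged

In east the two products together grow about in step with time. The last east reading gives a first pace: 51.0% of 0.67 mM in 60.0 s, or 0.00570 mM s⁻¹. At that pace the 1.0 mM of noon needs 2.93 min, less than the 3.0 min allowed.

That reading also suggests 1.88 partner taken per unit of solid substrate in the two products, counting two per bis adduct. Noon therefore asks for 1.88 mM, less than its 3.00 mM, and solid substrate is the limiting reagent there. The 0.800 mM of dawn pays for about 0.426 mM, so this reckoning leaves about 57.4% of dawn's charge solid, more than the part dissolved.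

The weak link is the pace: the margin of 0.0700 min is smaller than the 0.162 min carried by the scatter of one sum. A line through zero over all the east sums gives 0.00583 mM s⁻¹. This pace of solid substrate into product is the feed. Taken over unchanged from east, where the charge was smaller, the feed gives noon an estimated clearing time of 2.86 min, less than the time allowed. Assuming that single product holds the same share of the charge as its east mean of 6.20%, this reckoning puts bis adduct, the larger holder in noon, at 93.8%.

The forecast, which also has “the solid dissolves slowly at a near-constant rate”, names bis adduct for noon and solid substrate for dawn, with 85% of bis adduct, lower than this reckoning.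

The flask gives bis adduct for noon, solid substrate for dawn and 88.9% of bis adduct.

    starting material + partner → single product + released group (k = 300 M⁻¹ s⁻¹)
    starting material + partner → other mono adduct + released group (k = 28.0 M⁻¹ s⁻¹)
    partner + single product → bis adduct + released group (k = 55.0 M⁻¹ s⁻¹)
    partner + other mono adduct → bis adduct + released group (k = 840 M⁻¹ s⁻¹)
    partner → decomposition product (k = 1.20 × 10⁻⁴ s⁻¹)
    solid substrate ⇌ starting material, rate k6*(cs6 - [starting material]) while solid is left; crystals form when [starting material] > cs6 (solubility = 0.0400 mM, k = 0.170 s⁻¹)

Noon dissolved 96.5% of its charge in 3.0 min, on average 0.00536 mM s⁻¹, below the feed of 0.00583 mM s⁻¹, while starting material was made 1.01 times as fast as it was used up, each step taken net, at 1.42 min; with the other settings held, a charge of 1.06 mM or a time of 2.81 min moves the bis adduct of noon by 5 points. Dawn dissolved 0.00356 mM s⁻¹ over its first 1.50 min, below the feed, with partner down to 38.4%, and ended with 7.85% of its partner and 53.2% of the solid substrate left.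

The runs stem from a simulated flask for substances that don't exist.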